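## Retrosynthetic overview

1. The target comes from a fully protected diaryl ether (two MOM ethers, one aryl methyl ether, one tert-butyl ester) by a single BCl3 deprotection; the ring A methyl ester is carried unchanged.
2. The diaryl ether C–O bond is cut to a ring A phenol and a ring B aryl fluoride flanked by CHO and CO2t-Bu (SNAr).
3. The ring A phenol comes from a C5 aldehyde (Baeyer–Villiger/Dakin), made by Rieche formylation of methyl 2,4-dihydroxy-3,6-dimethylbenzoate. That arene comes from a cyclohexane-1,3-dione built by intermolecular Michael addition of dimethyl malonate to (E)-hex-4-en-3-one (key C–C bond) and Claisen ring closure.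
4. The ring B fluoride comes from 3-fluoro-5-methylphenol by O-methylation, para-bromination, directed ortho-lithiation/formylation, chlorination, acetal protection and Br–Li exchange/Boc2O.
5. Ring order: ring A is the only ring constructed (carbocycle first, then aromatised); ring B is a purchased benzene; the two rings are joined in the penultimate step.

Assumption: the target has no stereocentre and no configurationally stable axis, so the achiral compound drawn is the single stereoisomer asked for.

## Route

Step 1
Reactants: 1 dimethyl malonate; 2 (E)-hex-4-en-3-one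
Product: 4 methyl 3,6-dimethyl-2,4-dioxocyclohexane-1-carboxylate, via dimethyl 2-(4-oxohexan-2-yl)propanedioate 3 (not isolated)
Conditions: NaOMe (1.1 equiv), MeOH, reflux; then aq. HCl, 0 °C
Reagents that add atoms: none
Why: The malonate anion adds to the enone β-carbon in an intermolecular Michael reaction (the bond that joins the two building blocks), and the ketone enolate then closes the six-membered ring by an intramolecular Claisen (Dieckmann-type) condensation; the sp3 stereocentres formed are erased on aromatisation.

Step 2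
Reactants: 4 methyl 3,6-dimethyl-2,4-dioxocyclohexane-1-carboxylate
Product: 5 methyl 2,4-dihydroxy-3,6-dimethylbenzoate
Conditions: DDQ (1.05 equiv), 1,4-dioxane, reflux
Reagents that add atoms: none
Why: Quinone dehydrogenation of the enolised 1,3-dione (hydride abstraction, then tautomerisation) is driven by formation of the aromatic resorcylate.

Step 3
Reactants: 5 methyl 2,4-dihydroxy-3,6-dimethylbenzoate
Product: 6 methyl 5-formyl-2,4-dihydroxy-3,6-dimethylbenzoate
Conditions: Cl2CHOMe, TiCl4, CH2Cl2, 0 °C → rt; then H2O
Reagents that add atoms: dichloromethyl methyl ether, COC(Cl)Cl; water, O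
Why: In this Rieche formylation the electrophile can only attack C5, the single free ring position (ortho to one hydroxyl, para to the other), and aqueous work-up hydrolyses the α-chloro ether to the aldehyde.

Step 4
Reactants: 6 methyl 5-formyl-2,4-dihydroxy-3,6-dimethylbenzoate
Product: 7 methyl 5-formyl-2,4-bis(methoxymethoxy)-3,6-dimethylbenzoate
Conditions: NaH (2.4 equiv), DMF, 0 °C; MOMCl (2.4 equiv), 0 °C → rt
Reagents that add atoms: chloromethyl methyl ether, COCCl
Why: Williamson-type O-alkylation of both sodium phenoxides; NaH is used because both hydroxyls are hydrogen-bonded to carbonyl groups.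

Step 5
Reactants: 7 methyl 5-formyl-2,4-bis(methoxymethoxy)-3,6-dimethylbenzoate
Product: 9 methyl 5-hydroxy-2,4-bis(methoxymethoxy)-3,6-dimethylbenzoate, via methyl 5-(formyloxy)-2,4-bis(methoxymethoxy)-3,6-dimethylbenzoate 8 (not isolated)
Conditions: mCPBA, CH2Cl2, 0 °C → rt; then K2CO3 (0.3 equiv), MeOH, rt, under Ar
Reagents that add atoms: 3-chloroperoxybenzoic acid, OOC(=O)c1cccc(Cl)c1
Why: In this Baeyer–Villiger (Dakin-type) oxidation the electron-rich aryl group (ortho and para alkoxy) migrates in preference to hydride to give the aryl formate, which base-catalysed methanolysis cleaves without touching the hindered methyl ester or the MOM ethers.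

Step 6
Reactants: 10 3-fluoro-5-methylphenol
Product: 11 1-fluoro-3-methoxy-5-methylbenzene
Conditions: MeI, K2CO3, acetone, reflux
Reagents that add atoms: iodomethane, CI
Why: Williamson O-methylation (SN2) of the phenoxide gives an ether that survives every later step and also serves as the ortho-directing group.

Step 7
Reactants: 11 1-fluoro-3-methoxy-5-methylbenzene
Product: 12 2-bromo-1-fluoro-5-methoxy-3-methylbenzene
Conditions: NBS, MeCN, 0 °C → rt
Reagents that add atoms: N-bromosuccinimide, O=C1CCC(=O)N1Br
Why: Electrophilic aromatic bromination with NBS in MeCN is strongly para-selective for anisoles, so bromine enters para to OMe between F and CH3 (any ortho isomer is removed by chromatography).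

Step 8
Reactants: 12 2-bromo-1-fluoro-5-methoxy-3-methylbenzene
Product: 14 3-bromo-2-fluoro-6-methoxy-4-methylbenzaldehyde, via (3-bromo-2-fluoro-6-methoxy-4-methylphenyl)lithium 13 (not isolated)
Conditions: LiN(i-Pr)2 (LDA, 1.1 equiv), THF, −78 °C; DMF, −78 → 0 °C; then aq. HCl
Reagents that add atoms: N,N-dimethylformamide, CN(C)C=O
Why: In this directed ortho-metalation the proton flanked by F and OMe is the most acidic, the amide base does not exchange the bromide, and the aryllithium (kept at −78 °C to avoid LiF loss) is formylated by DMF.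

Step 9
Reactants: 14 3-bromo-2-fluoro-6-methoxy-4-methylbenzaldehyde
Product: 15 3-bromo-5-chloro-2-fluoro-6-methoxy-4-methylbenzaldehyde
Conditions: NCS (1.1 equiv), CF3SO3H (0.2 equiv), MeCN, rt → 50 °C, dark
Reagents that add atoms: N-chlorosuccinimide, O=C1CCC(=O)N1Cl
Why: Acid-activated NCS chlorinates by electrophilic aromatic substitution at the single remaining ring C–H, which is ortho to OMe and CH3 and para to F.

Step 10
Reactants: 15 3-bromo-5-chloro-2-fluoro-6-methoxy-4-methylbenzaldehyde
Product: 16 1-bromo-3-chloro-5-(dimethoxymethyl)-6-fluoro-4-methoxy-2-methylbenzene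
Conditions: HC(OMe)3, MeOH, p-TsOH (5 mol %), 50 °C; then Et3N (trace)
Reagents that add atoms: trimethyl orthoformate, COC(OC)OC; methanol, CO
Why: Acid-catalysed acetalisation, driven by the orthoformate as water scavenger, masks the aldehyde before the organolithium step.

Step 11
Reactants: 16 1-bromo-3-chloro-5-(dimethoxymethyl)-6-fluoro-4-methoxy-2-methylbenzene
Product: 18 tert-butyl 3-chloro-5-(dimethoxymethyl)-6-fluoro-4-methoxy-2-methylbenzoate, via [3-chloro-5-(dimethoxymethyl)-6-fluoro-4-methoxy-2-methylphenyl]lithium 17 (not isolated)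
Conditions: n-BuLi (1.05 equiv), THF, −78 °C; Boc2O (1.5 equiv), −78 °C → rt; then H2O
Reagents that add atoms: di-tert-butyl dicarbonate, CC(C)(C)OC(=O)OC(=O)OC(C)(C)C
Why: Bromine–lithium exchange is far faster at −78 °C than chlorine exchange or any deprotonation, and acylation of the aryllithium by Boc2O gives a di-ortho-substituted tert-butyl ester that cannot over-add.

Step 12
Reactants: 18 tert-butyl 3-chloro-5-(dimethoxymethyl)-6-fluoro-4-methoxy-2-methylbenzoate
Product: 19 tert-butyl 3-chloro-6-fluoro-5-formyl-4-methoxy-2-methylbenzoate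
Conditions: 1 M aq. HCl, THF, rt
Reagents that add atoms: water, O
Why: Acid-catalysed acetal hydrolysis proceeds at room temperature, where dilute acid does not cleave the hindered tert-butyl ester or the aryl methyl ether.

Step 13
Reactants: 9 methyl 5-hydroxy-2,4-bis(methoxymethoxy)-3,6-dimethylbenzoate; 19 tert-butyl 3-chloro-6-fluoro-5-formyl-4-methoxy-2-methylbenzoate
Product: 20 methyl 5-[2-(tert-butoxycarbonyl)-4-chloro-6-formyl-5-methoxy-3-methylphenoxy]-2,4-bis(methoxymethoxy)-3,6-dimethylbenzoate
Conditions: Cs2CO3 (1.5 equiv), DMF, 70 °C, under Ar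
Reagents that add atoms: none
Why: In this nucleophilic aromatic substitution (SNAr) the fluoride is activated by the ortho formyl and ortho ester groups, which stabilise the Meisenheimer complex, while the chloride (meta to both carbonyls) is unactivated and stays.

Step 14
Reactants: 20 methyl 5-[2-(tert-butoxycarbonyl)-4-chloro-6-formyl-5-methoxy-3-methylphenoxy]-2,4-bis(methoxymethoxy)-3,6-dimethylbenzoate
Product: 21 3-chloro-5-formyl-4-hydroxy-6-[2,4-dihydroxy-5-(methoxycarbonyl)-3,6-dimethylphenoxy]-2-methylbenzoic acid (target)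
Conditions: BCl3 (8 equiv), CH2Cl2, −78 °C → rt; then H2O
Reagents that add atoms: none
Why: Lewis acid dealkylation by BCl3 removes the two MOM acetals, the tert-butyl ester and the methyl ether chelated to the ortho formyl group in one operation, while the ring A methyl ester, the aldehyde, the aryl chloride and the diaryl ether are inert to BCl3 at or below room temperature.

## Compound list

1 | dimethyl malonate | COC(=O)CC(=O)OC | starting material
2 | (E)-hex-4-en-3-one | CCC(=O)/C=C/C | starting material
3 | dimethyl 2-(4-oxohexan-2-yl)propanedioate (racemic Michael adduct, not isolated) | COC(=O)C(C(=O)OC)C(C)CC(=O)CC | intermediate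
4 | methyl 3,6-dimethyl-2,4-dioxocyclohexane-1-carboxylate (mixture of diastereomers and enol tautomers; stereocentres removed in step 2) | COC(=O)C1C(C)CC(=O)C(C)C1=O | intermediate
5 | methyl 2,4-dihydroxy-3,6-dimethylbenzoate | COC(=O)c1c(C)cc(O)c(C)c1O | intermediate
6 | methyl 5-formyl-2,4-dihydroxy-3,6-dimethylbenzoate | COC(=O)c1c(C)c(C=O)c(O)c(C)c1O | intermediate
7 | methyl 5-formyl-2,4-bis(methoxymethoxy)-3,6-dimethylbenzoate | COC(=O)c1c(C)c(C=O)c(OCOC)c(C)c1OCOC | intermediate
8 | methyl 5-(formyloxy)-2,4-bis(methoxymethoxy)-3,6-dimethylbenzoate (not isolated) | COC(=O)c1c(C)c(OC=O)c(OCOC)c(C)c1OCOC | intermediate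
9 | methyl 5-hydroxy-2,4-bis(methoxymethoxy)-3,6-dimethylbenzoate | COC(=O)c1c(C)c(O)c(OCOC)c(C)c1OCOC | intermediate
10 | 3-fluoro-5-methylphenol | Cc1cc(O)cc(F)c1 | starting material
11 | 1-fluoro-3-methoxy-5-methylbenzene | COc1cc(C)cc(F)c1 | intermediate
12 | 2-bromo-1-fluoro-5-methoxy-3-methylbenzene | COc1cc(C)c(Br)c(F)c1 | intermediate
13 | (3-bromo-2-fluoro-6-methoxy-4-methylphenyl)lithium (not isolated) | [Li]c1c(F)c(Br)c(C)cc1OC | intermediate
14 | 3-bromo-2-fluoro-6-methoxy-4-methylbenzaldehyde | COc1cc(C)c(Br)c(F)c1C=O | intermediate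
15 | 3-bromo-5-chloro-2-fluoro-6-methoxy-4-methylbenzaldehyde | COc1c(Cl)c(C)c(Br)c(F)c1C=O | intermediate
16 | 1-bromo-3-chloro-5-(dimethoxymethyl)-6-fluoro-4-methoxy-2-methylbenzene (dimethyl acetal of 15) | COc1c(Cl)c(C)c(Br)c(F)c1C(OC)OC | intermediate
17 | [3-chloro-5-(dimethoxymethyl)-6-fluoro-4-methoxy-2-methylphenyl]lithium (not isolated) | [Li]c1c(C)c(Cl)c(OC)c(C(OC)OC)c1F | intermediate
18 | tert-butyl 3-chloro-5-(dimethoxymethyl)-6-fluoro-4-methoxy-2-methylbenzoate | COc1c(Cl)c(C)c(C(=O)OC(C)(C)C)c(F)c1C(OC)OC | intermediate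
19 | tert-butyl 3-chloro-6-fluoro-5-formyl-4-methoxy-2-methylbenzoate | COc1c(Cl)c(C)c(C(=O)OC(C)(C)C)c(F)c1C=O | intermediate
20 | methyl 5-[2-(tert-butoxycarbonyl)-4-chloro-6-formyl-5-methoxy-3-methylphenoxy]-2,4-bis(methoxymethoxy)-3,6-dimethylbenzoate | COC(=O)c1c(C)c(Oc2c(C=O)c(OC)c(Cl)c(C)c2C(=O)OC(C)(C)C)c(OCOC)c(C)c1OCOC | intermediate
21 | 3-chloro-5-formyl-4-hydroxy-6-[2,4-dihydroxy-5-(methoxycarbonyl)-3,6-dimethylphenoxy]-2-methylbenzoic acid (achiral) | COC(=O)c1c(C)c(Oc2c(C=O)c(O)c(Cl)c(C)c2C(=O)O)c(O)c(C)c1O | target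

## Step count and risk

Total steps: 14. Longest linear sequence: 9 steps (steps 6–14, from 3-fluoro-5-methylphenol); the ring A branch is steps 1–5 and joins at step 13.

The three steps most likely to fail, most risky first:

Step 13 (SNAr to a diaryl ether with four ortho substituents). The hindered phenoxide may react slowly with a fluoride shielded by the twisted tert-butyl ester. The fallback sets out from phenol 9 and aldehyde 15, so that the ether is made before the carboxyl carbon is installed. SNAr of 9 on 15 (Cs2CO3, DMF, 70 °C; fluorine now flanked by CHO and Br) gives methyl 5-(2-bromo-4-chloro-6-formyl-5-methoxy-3-methylphenoxy)-2,4-bis(methoxymethoxy)-3,6-dimethylbenzoate F1. Hydroxycarbonylation of the aryl bromide (Pd(OAc)2, di(1-adamantyl)-n-butylphosphine, CO, K2CO3, H2O/1,4-dioxane, 100 °C) then gives 3-chloro-5-formyl-4-methoxy-6-[5-(methoxycarbonyl)-2,4-bis(methoxymethoxy)-3,6-dimethylphenoxy]-2-methylbenzoic acid F2. BCl3 (CH2Cl2, −78 °C → rt) removes the MOM and methyl groups and the fallback comes back to the route at target 21.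

Step 9 (chlorination of a deactivated anisaldehyde). The ring carries CHO, Br and F, so the reaction may be slow or give some ipso attack at the C–Br carbon. The fallback sets out from 14 and chlorinates at the phenol stage instead. BCl3 (CH2Cl2, 0 °C) cleaves the methyl ether ortho to the formyl group to give 3-bromo-2-fluoro-6-hydroxy-4-methylbenzaldehyde F3. SO2Cl2 (CH2Cl2, 0 °C → rt) chlorinates this much more activated salicylaldehyde at its only open position to give 3-bromo-5-chloro-2-fluoro-6-hydroxy-4-methylbenzaldehyde F4. Remethylation (MeI, K2CO3, DMF, rt) brings the fallback back to the route at 15.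

Step 2 (DDQ aromatisation). Over-oxidation of the electron-rich resorcylate or incomplete dehydrogenation is possible. The fallback sets out from 4 and aromatises by halogenation instead. Br2 (2.2 equiv, AcOH, rt → 50 °C) brominates and dehydrobrominates the dione and also brominates C5, giving methyl 5-bromo-2,4-dihydroxy-3,6-dimethylbenzoate F5. Hydrodebromination (H2 1 atm, Pd/C, NaOAc, MeOH, rt) brings the fallback back to the route at 5.

Further compounds
F1 | step 13 | methyl 5-(2-bromo-4-chloro-6-formyl-5-methoxy-3-methylphenoxy)-2,4-bis(methoxymethoxy)-3,6-dimethylbenzoate | COC(=O)c1c(C)c(Oc2c(C=O)c(OC)c(Cl)c(C)c2Br)c(OCOC)c(C)c1OCOC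
F2 | step 13 | 3-chloro-5-formyl-4-methoxy-6-[5-(methoxycarbonyl)-2,4-bis(methoxymethoxy)-3,6-dimethylphenoxy]-2-methylbenzoic acid | COC(=O)c1c(C)c(Oc2c(C=O)c(OC)c(Cl)c(C)c2C(=O)O)c(OCOC)c(C)c1OCOC
F3 | step 9 | 3-bromo-2-fluoro-6-hydroxy-4-methylbenzaldehyde | Oc1cc(C)c(Br)c(F)c1C=O
F4 | step 9 | 3-bromo-5-chloro-2-fluoro-6-hydroxy-4-methylbenzaldehyde | Oc1c(Cl)c(C)c(Br)c(F)c1C=O
F5 | step 2 | methyl 5-bromo-2,4-dihydroxy-3,6-dimethylbenzoate | COC(=O)c1c(C)c(Br)c(O)c(C)c1O
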